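**Plan**

- Retrosynthesis: the C5 hydroxyl is traced back to a benzyl ether and the C2 acetate to a free phenol. The benzene ring is then cut at three bonds, C5–C6, C1–C2 and C2–C3. This gives a terminal alkyne (C6, C1 and the whole side chain), one CO (C2 with its oxygen) and a benzyloxy(2-methoxyvinyl)carbene of chromium (C5, C4, C3).
- Enabling feature: the ring is a hydroquinone whose para oxygens are capped differently. The C2 oxygen sits between the alkyl-bearing C1 and the methoxy-bearing C3. The C5 oxygen sits between the two ring CH carbons C4 and C6. A carbene/alkyne/CO benzannulation delivers exactly this pattern, with the CO-derived oxygen free and the carbene-derived oxygen etherified.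
- Forward order: the chain is joined first by two epoxide openings at CH2 (dodecyl Grignard on (R)-epichlorohydrin, then acetylide on the re-closed oxirane) and acetylated. The carbene arm is made from methyl vinyl ether and Cr(CO)6. The benzene ring, the only ring, is closed last on the alkyne terminus, followed by phenol acetylation and debenzylation.
- Stereochemistry: the single stereocenter (R, the acetoxy-bearing carbon) is C2 of (R)-epichlorohydrin. No bond to it is made or broken at any stage.

Key step: step 8

Remark: (Z)-1-bromo-2-methoxyethene is assumed to behave like its well-known ethoxy homologue in its preparation, in bromine–lithium exchange and in the stability of the derived vinyllithium at −78 °C.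

**Route**

Step 1
Reactants: 1 (R)-epichlorohydrin; 2 dodecylmagnesium bromide (C12H25MgBr)
Product: 3 (R)-1-chloropentadecan-2-ol
Conditions: 2 (1.2 equiv), CuI (10 mol %), THF, −40 → −20 °C; aq. NH4Cl
Reagents that add atoms: none
Why: Copper-catalysed Grignard opening of a terminal epoxide is an SN2 attack at the unsubstituted ring carbon that outpaces displacement of the primary chloride and leaves the C–O bond of the stereocenter intact, so the (R)-chlorohydrin should form directly.

Step 2
Reactants: 3 (R)-1-chloropentadecan-2-ol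
Product: 4 (R)-2-tridecyloxirane
Conditions: NaOH (powdered), Et2O, rt
Reagents that add atoms: none
Why: Intramolecular Williamson etherification (3-exo-tet displacement of chloride by the alkoxide) closes the oxirane at the CH2Cl carbon, and because the carbinol C–O bond is kept the descriptor stays R.

Step 3
Reactants: 4 (R)-2-tridecyloxirane; 5 lithium acetylide ethylenediamine complex (LiC≡CH·H2NCH2CH2NH2)
Product: 6 (R)-heptadec-1-yn-4-ol
Conditions: 5 (2.5 equiv), DMSO, 0 °C → rt; H2O
Reagents that add atoms: none
Why: SN2 alkynylation of a monosubstituted epoxide by acetylide in DMSO should occur only at the CH2 terminus, giving the homopropargylic alcohol with the stereocenter untouched.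

Step 4
Reactants: 6 (R)-heptadec-1-yn-4-ol
Product: 7 (R)-heptadec-1-yn-4-yl acetate
Conditions: Ac2O, pyridine, DMAP (cat.), CH2Cl2, 0 °C → rt
Reagents that add atoms: acetic anhydride CC(=O)OC(C)=O
Why: DMAP-catalysed O-acylation of a secondary alcohol proceeds with retention, installs the side-chain acetate of the target and removes the only nucleophile that could later trap a ketene.

Step 5
Reactants: 8 methyl vinyl ether
Product: 10 (Z)-1-bromo-2-methoxyethene, via 1,2-dibromo-1-methoxyethane 9 (not isolated)
Conditions: Br2 (1.0 equiv), CH2Cl2, −78 °C; then PhNEt2, solvent off, 90–100 °C; distillation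
Reagents that add atoms: bromine BrBr
Why: Electrophilic bromine addition to the enol ether followed by amine-mediated dehydrobromination of the α-bromo ether (E2-type loss of HBr) is the standard route to 2-alkoxyvinyl bromides and is expected to favour the Z isomer needed for a stable vinyllithium.

Step 6
Reactants: 10 (Z)-1-bromo-2-methoxyethene; 11 chromium hexacarbonyl, Cr(CO)6
Product: 14 tetramethylammonium pentacarbonyl[(Z)-3-methoxyacryloyl]chromate, via (Z)-2-methoxyvinyllithium 12 (not isolated), via lithium acylchromate 13 (not isolated)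
Conditions: t-BuLi (2.0 equiv), Et2O, −78 °C; Cr(CO)6, THF, −78 → 0 °C; solvent off; Me4NBr, degassed H2O, 0 °C; CH2Cl2 extraction
Reagents that add atoms: tetramethylammonium bromide C[N+](C)(C)C.[Br-]
Why: Bromine–lithium exchange with retention of alkene geometry and addition of the vinyllithium to a carbonyl ligand is the first half of the Fischer carbene synthesis, and cation metathesis gives the acyl chromate as a storable tetramethylammonium salt.

Step 7
Reactants: 14 tetramethylammonium pentacarbonyl[(Z)-3-methoxyacryloyl]chromate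
Product: 16 pentacarbonyl[benzyloxy((Z)-2-methoxyvinyl)carbene]chromium, via acetoxycarbene complex 15 (not isolated)
Conditions: AcBr (1.0 equiv), CH2Cl2, −40 °C; then BnOH (1.1 equiv), −40 → 0 °C; fast chromatography under Ar
Reagents that add atoms: benzyl alcohol OCc1ccccc1
Why: O-acylation of the acyl chromate gives a highly electrophilic acyloxycarbene that undergoes addition–elimination with benzyl alcohol at the carbene carbon, the established way to alkoxycarbene complexes that direct O-alkylation does not reach.

Step 8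
Reactants: 7 (R)-heptadec-1-yn-4-yl acetate; 16 pentacarbonyl[benzyloxy((Z)-2-methoxyvinyl)carbene]chromium
Product: 18 (R)-1-[5-(benzyloxy)-2-hydroxy-3-methoxyphenyl]pentadecan-2-yl acetate, via arene tricarbonylchromium complex 17 (not isolated)
Conditions: 16 (1.3 equiv), degassed THF (0.05 M), 50 °C, Ar; then air, daylight, Et2O, rt
Reagents that add atoms: none
Why: Dötz benzannulation: thermal loss of one CO from 16 lets the alkyne of 7 insert with its CH terminus bonded to the carbene carbon (C5–C6 bond), a CO ligand then inserts at the substituted alkyne carbon (C1–C2 bond) to give a chromium-bound dienylketene, and 6π electrocyclisation of the ketene carbon onto the methoxy-bearing vinyl carbon (C2–C3 bond) followed by enolisation gives the phenol as its Cr(CO)3 complex 17, which air should strip to 18. The closest known reaction type is the benzannulation of alkenyl(alkoxy)carbene complexes of chromium, β-oxygenated ones included, with terminal alkynes to give 4-alkoxyphenols. The benzene ring is thus closed in a formal [3+2+1] sense, its last bond by 6π electrocyclic closure, and the vinyl geometry of 16 is erased when that carbon becomes aromatic. No stereocenter is formed, and the acetoxy-bearing carbon, two atoms away from the alkyne, is a spectator. The step needs regioselective alkyne insertion, which the terminal alkyne secures sterically by placing its substituted carbon next to the CO-derived C2, and it needs phenol formation over CO-free cyclopentannulation, which chromium, an alkoxy rather than amino carbene and an ether solvent favour. The side-chain oxygen is already an acetate and cannot trap the ketene as a lactone, and release without (NH4)2Ce(NO3)6 keeps the electron-rich ring from being oxidised to the quinone.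

Step 9
Reactants: 18 (R)-1-[5-(benzyloxy)-2-hydroxy-3-methoxyphenyl]pentadecan-2-yl acetate
Product: 19 (R)-1-[2-acetoxy-5-(benzyloxy)-3-methoxyphenyl]pentadecan-2-yl acetate
Conditions: Ac2O (3 equiv), Et3N, DMAP (0.2 equiv), CH2Cl2, rt
Reagents that add atoms: acetic anhydride CC(=O)OC(C)=O
Why: DMAP-catalysed acetylation overcomes the hindrance of the doubly ortho-substituted phenol, and since both oxygens end up acetylated any prior acetyl shift between the side chain and the phenol is harmless.

Step 10
Reactants: 19 (R)-1-[2-acetoxy-5-(benzyloxy)-3-methoxyphenyl]pentadecan-2-yl acetate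
Product: 20 (R)-1-(2-acetoxy-5-hydroxy-3-methoxyphenyl)pentadecan-2-yl acetate (CNP0236046.1)
Conditions: H2 (1 atm), 10% Pd/C, EtOAc, rt
Reagents that add atoms: none
Why: Catalytic hydrogenolysis cleaves the benzyl aryl ether under neutral conditions that leave the aryl acetate, the alkyl acetate and the stereocenter untouched, and the freed hydroxyl is para to the aryl acetate so no acyl migration is possible.

**Compound list**

1 | (R)-epichlorohydrin, (R)-2-(chloromethyl)oxirane | ClC[C@H]1CO1 | starting material
2 | dodecylmagnesium bromide, C12H25MgBr | CCCCCCCCCCCC[Mg]Br | starting material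
3 | (R)-1-chloropentadecan-2-ol | CCCCCCCCCCCCC[C@@H](O)CCl | intermediate
4 | (R)-2-tridecyloxirane | CCCCCCCCCCCCC[C@@H]1CO1 | intermediate
5 | lithium acetylide ethylenediamine complex, LiC≡CH·H2NCH2CH2NH2 | [Li]C#C.NCCN | starting material
6 | (R)-heptadec-1-yn-4-ol | CCCCCCCCCCCCC[C@@H](O)CC#C | intermediate
7 | (R)-heptadec-1-yn-4-yl acetate | CCCCCCCCCCCCC[C@H](CC#C)OC(C)=O | intermediate
8 | methyl vinyl ether | COC=C | starting material
9 | 1,2-dibromo-1-methoxyethane (racemic) | COC(Br)CBr | intermediate (not isolated)
10 | (Z)-1-bromo-2-methoxyethene | CO/C=C\Br | intermediate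
11 | chromium hexacarbonyl, Cr(CO)6 | O=C=[Cr](=C=O)(=C=O)(=C=O)(=C=O)=C=O | starting material
12 | (Z)-2-methoxyvinyllithium | CO/C=C\[Li] | intermediate (not isolated)
13 | lithium pentacarbonyl[(Z)-3-methoxyacryloyl]chromate | [Li+].[O-]C(/C=C\OC)=[Cr](=C=O)(=C=O)(=C=O)(=C=O)=C=O | intermediate (not isolated)
14 | tetramethylammonium pentacarbonyl[(Z)-3-methoxyacryloyl]chromate | C[N+](C)(C)C.[O-]C(/C=C\OC)=[Cr](=C=O)(=C=O)(=C=O)(=C=O)=C=O | intermediate
15 | pentacarbonyl[acetoxy((Z)-2-methoxyvinyl)carbene]chromium | CC(=O)OC(/C=C\OC)=[Cr](=C=O)(=C=O)(=C=O)(=C=O)=C=O | intermediate (not isolated)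
16 | pentacarbonyl[benzyloxy((Z)-2-methoxyvinyl)carbene]chromium | O=C=[Cr](=C=O)(=C=O)(=C=O)(=C=O)=C(OCc1ccccc1)/C=C\OC | intermediate
17 | tricarbonyl{η6-(R)-1-[5-(benzyloxy)-2-hydroxy-3-methoxyphenyl]pentadecan-2-yl acetate}chromium (η6 bonding drawn as two dot-separated parts) | CCCCCCCCCCCCC[C@H](Cc1cc(OCc2ccccc2)cc(OC)c1O)OC(C)=O.O=C=[Cr](=C=O)=C=O | intermediate (not isolated)
18 | (R)-1-[5-(benzyloxy)-2-hydroxy-3-methoxyphenyl]pentadecan-2-yl acetate | CCCCCCCCCCCCC[C@H](Cc1cc(OCc2ccccc2)cc(OC)c1O)OC(C)=O | intermediate
19 | (R)-1-[2-acetoxy-5-(benzyloxy)-3-methoxyphenyl]pentadecan-2-yl acetate | CCCCCCCCCCCCC[C@H](Cc1cc(OCc2ccccc2)cc(OC)c1OC(C)=O)OC(C)=O | intermediate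
20 | (R)-1-(2-acetoxy-5-hydroxy-3-methoxyphenyl)pentadecan-2-yl acetate, CNP0236046.1 | CCCCCCCCCCCCC[C@H](Cc1cc(O)cc(OC)c1OC(C)=O)OC(C)=O | target

**Count**

Total steps: 10. Longest linear sequence: 7 steps (steps 1, 2, 3, 4, 8, 9, 10); the carbene arm (steps 5, 6, 7) is a 3-step branch joined at step 8.

**Steps most likely to fail**

1. Step 8. The β-methoxy donor raises electron density at chromium and can slow CO insertion, so the alkyne-inserted vinylcarbene may cyclise without CO (cyclopentannulation), or the terminal alkyne may oligomerise. The fallback sets out from epoxide 4, abandons the arene construction, and comes back at 19.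
   - Commercial 5-bromovanillin (3-bromo-4-hydroxy-5-methoxybenzaldehyde) is protected with MOMCl and iPr2NEt to give 3-bromo-5-methoxy-4-(methoxymethoxy)benzaldehyde F1.
   - Baeyer–Villiger oxidation (mCPBA, NaHCO3, CH2Cl2) should give 3-bromo-5-methoxy-4-(methoxymethoxy)phenyl formate F2, which K2CO3 in MeOH cleaves to 3-bromo-5-methoxy-4-(methoxymethoxy)phenol F3.
   - Benzylation (BnBr, K2CO3, DMF) gives 5-(benzyloxy)-1-bromo-3-methoxy-2-(methoxymethoxy)benzene F4.
   - Bromine–lithium exchange (n-BuLi, THF, −78 °C) gives [5-(benzyloxy)-3-methoxy-2-(methoxymethoxy)phenyl]lithium F5. With BF3·OEt2 at −78 °C this opens epoxide 4 at CH2 to give (R)-1-[5-(benzyloxy)-3-methoxy-2-(methoxymethoxy)phenyl]pentadecan-2-ol F6, the stereocenter again being a spectator.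
   - HCl in MeOH removes the MOM group to give (R)-1-[5-(benzyloxy)-2-hydroxy-3-methoxyphenyl]pentadecan-2-ol F7.
   - Ac2O, Et3N and DMAP acetylate both hydroxyls to give 19.

2. Step 7. The acetoxycarbene may decompose before alcoholysis, or benzyl alcohol may add at the vinylogous position and exchange the methoxy group. The fallback sets out from 14 (with alkyne 7), keeps the benzannulation, and comes back at the target 20.
   - O-Methylation of 14 with Me3OBF4 (CH2Cl2, 0 °C) gives pentacarbonyl[methoxy((Z)-2-methoxyvinyl)carbene]chromium F8.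
   - Benzannulation with 7 (THF, 50 °C) should give (R)-1-(2-hydroxy-3,5-dimethoxyphenyl)pentadecan-2-yl acetate F9, which is not isolated.
   - Oxidative work-up with (NH4)2Ce(NO3)6 in aqueous MeCN converts it to (R)-1-(5-methoxy-3,6-dioxocyclohexa-1,4-dien-1-yl)pentadecan-2-yl acetate F10, removing the carbene-derived methyl.
   - Na2S2O4 (EtOAc/H2O) reduces the quinone to (R)-1-(2,5-dihydroxy-3-methoxyphenyl)pentadecan-2-yl acetate F11.
   - TBSCl and imidazole (DMF, 0 °C) should silylate only the unhindered C5 hydroxyl, giving (R)-1-[5-(tert-butyldimethylsilyloxy)-2-hydroxy-3-methoxyphenyl]pentadecan-2-yl acetate F12.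
   - Ac2O, Et3N and DMAP acetylate the hindered C2 phenol to give (R)-1-[2-acetoxy-5-(tert-butyldimethylsilyloxy)-3-methoxyphenyl]pentadecan-2-yl acetate F13.
   - HF·pyridine in THF removes the silyl group to give 20.

3. Step 6. The vinyllithium may lose lithium methoxide by β-elimination (to acetylene) on warming before the poorly soluble Cr(CO)6 captures it. The fallback sets out from 11, reverses the polarity so that the acyl group arrives as an electrophile, and comes back at 18.
   - Commercial methyl (E)-3-methoxyacrylate is saponified (NaOH, then acid) to (E)-3-methoxyacrylic acid F14, which oxalyl chloride with catalytic DMF converts to (E)-3-methoxyacryloyl chloride F15.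
   - Cr(CO)6 11 is reduced with potassium graphite C8K in THF to dipotassium pentacarbonylchromate F16.
   - Acylation of F16 with F15 at −78 °C gives potassium pentacarbonyl[(E)-3-methoxyacryloyl]chromate F17, and Me4NBr in water gives tetramethylammonium pentacarbonyl[(E)-3-methoxyacryloyl]chromate F18.
   - As in step 7, AcBr gives pentacarbonyl[acetoxy((E)-2-methoxyvinyl)carbene]chromium F19, and benzyl alcohol gives pentacarbonyl[benzyloxy((E)-2-methoxyvinyl)carbene]chromium F20.
   - F20 reacts with 7 under the conditions of step 8; the vinyl geometry is lost on aromatisation, so the product is 18.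

Further compounds
F1 | step 8 | 3-bromo-5-methoxy-4-(methoxymethoxy)benzaldehyde | COCOc1c(Br)cc(C=O)cc1OC
F2 | step 8 | 3-bromo-5-methoxy-4-(methoxymethoxy)phenyl formate | COCOc1c(Br)cc(OC=O)cc1OC
F3 | step 8 | 3-bromo-5-methoxy-4-(methoxymethoxy)phenol | COCOc1c(Br)cc(O)cc1OC
F4 | step 8 | 5-(benzyloxy)-1-bromo-3-methoxy-2-(methoxymethoxy)benzene | COCOc1c(Br)cc(OCc2ccccc2)cc1OC
F5 | step 8 | [5-(benzyloxy)-3-methoxy-2-(methoxymethoxy)phenyl]lithium | COCOc1c([Li])cc(OCc2ccccc2)cc1OC
F6 | step 8 | (R)-1-[5-(benzyloxy)-3-methoxy-2-(methoxymethoxy)phenyl]pentadecan-2-ol | CCCCCCCCCCCCC[C@@H](O)Cc1cc(OCc2ccccc2)cc(OC)c1OCOC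
F7 | step 8 | (R)-1-[5-(benzyloxy)-2-hydroxy-3-methoxyphenyl]pentadecan-2-ol | CCCCCCCCCCCCC[C@@H](O)Cc1cc(OCc2ccccc2)cc(OC)c1O
F8 | step 7 | pentacarbonyl[methoxy((Z)-2-methoxyvinyl)carbene]chromium | COC(/C=C\OC)=[Cr](=C=O)(=C=O)(=C=O)(=C=O)=C=O
F9 | step 7 | (R)-1-(2-hydroxy-3,5-dimethoxyphenyl)pentadecan-2-yl acetate | CCCCCCCCCCCCC[C@H](Cc1cc(OC)cc(OC)c1O)OC(C)=O
F10 | step 7 | (R)-1-(5-methoxy-3,6-dioxocyclohexa-1,4-dien-1-yl)pentadecan-2-yl acetate | CCCCCCCCCCCCC[C@H](CC1=CC(=O)C=C(OC)C1=O)OC(C)=O
F11 | step 7 | (R)-1-(2,5-dihydroxy-3-methoxyphenyl)pentadecan-2-yl acetate | CCCCCCCCCCCCC[C@H](Cc1cc(O)cc(OC)c1O)OC(C)=O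
F12 | step 7 | (R)-1-[5-(tert-butyldimethylsilyloxy)-2-hydroxy-3-methoxyphenyl]pentadecan-2-yl acetate | CCCCCCCCCCCCC[C@H](Cc1cc(O[Si](C)(C)C(C)(C)C)cc(OC)c1O)OC(C)=O
F13 | step 7 | (R)-1-[2-acetoxy-5-(tert-butyldimethylsilyloxy)-3-methoxyphenyl]pentadecan-2-yl acetate | CCCCCCCCCCCCC[C@H](Cc1cc(O[Si](C)(C)C(C)(C)C)cc(OC)c1OC(C)=O)OC(C)=O
F14 | step 6 | (E)-3-methoxyacrylic acid | CO/C=C/C(=O)O
F15 | step 6 | (E)-3-methoxyacryloyl chloride | CO/C=C/C(=O)Cl
F16 | step 6 | dipotassium pentacarbonylchromate, K2Cr(CO)5 | [K+].[K+].O=C=[Cr-2](=C=O)(=C=O)(=C=O)=C=O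
F17 | step 6 | potassium pentacarbonyl[(E)-3-methoxyacryloyl]chromate | [K+].[O-]C(/C=C/OC)=[Cr](=C=O)(=C=O)(=C=O)(=C=O)=C=O
F18 | step 6 | tetramethylammonium pentacarbonyl[(E)-3-methoxyacryloyl]chromate | C[N+](C)(C)C.[O-]C(/C=C/OC)=[Cr](=C=O)(=C=O)(=C=O)(=C=O)=C=O
F19 | step 6 | pentacarbonyl[acetoxy((E)-2-methoxyvinyl)carbene]chromium | CC(=O)OC(/C=C/OC)=[Cr](=C=O)(=C=O)(=C=O)(=C=O)=C=O
F20 | step 6 | pentacarbonyl[benzyloxy((E)-2-methoxyvinyl)carbene]chromium | O=C=[Cr](=C=O)(=C=O)(=C=O)(=C=O)=C(OCc1ccccc1)/C=C/OC
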